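A turnover, one product molecule per molecule of free catalyst charged, is the unit to count in. By the first reading of the dusk run the catalyst had done 6.00 of them, each taking either a left-handed or a right-handed substrate. Both substrates meet the same c(reagent) and c(free catalyst), however much catalyst sits in the resting dimer, so these factors cancel between them. With f the fraction of a substrate's charge left, and while racemization stays small, ln f(left) = s ln f(right), where s, the selectivity factor, is the ratio of the two rate constants.

common to all: left-handed substrate 0.20 M; right-handed substrate 0.20 M; free catalyst 26 mM

| run | reagent | racemization catalyst | temperature | remark | time |
|---|---|---|---|---|---|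
| dusk | 0.80 M | 15 mM | 70 °C | run made earlier |  |
| spring | 0.80 M | 60 mM | 92 °C | run made earlier |  |
| blue | 0.800 M | 30 mM | 100 °C |  | 10 h |
| green | 0.800 M | 30 mM | 60 °C |  | 10 h |
| red | 0.800 M | 30 mM | 80 °C |  | 10 h |

- dusk (time / h: left-handed product / %, right-handed product / %): 4.00: 31, 8; 12.0: 41, 17; 25.0: 48, 27; 40.0: 48, 35; 48.0: 51, 36
- spring (time / h: left-handed product / %, right-handed product / %): 2.50: 41, 26; 5.00: 51, 36; 8.00: 54, 44; 10.0: 51, 41; 12.0: 48, 44

(scatter of a reading: 2 percentage points)

- free catalyst is single-handed; left-handed substrate and right-handed substrate are mirror images of each other, charged as a racemate, each of them at the stated concentration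
- candidate steps: reagent + free catalyst + right-handed substrate -> free catalyst + right-handed product; left-handed substrate + racemization catalyst <-> right-handed substrate + racemization catalyst; 2 free catalyst <-> resting dimer; reagent + free catalyst + left-handed substrate -> free catalyst + left-handed product
- an excess is below zero if the other one leads

- the best flask by excess of left-handed product over right-handed product; "all alike" if 1.5 percentage points covers them all (blue / green / red / all alike)
- excess of left-handed product over right-handed product at the end, blue
- excess of left-handed product over right-handed product at the end, green
- excess of left-handed product over right-handed product at the end, red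

You can read s from the runs in two ways. The raw way is the ratio of the products at the first reading: 3.88 for dusk and 1.58 for spring. The other way is the logarithm rule, taking f as one minus twice the product's share, since each substrate was half of the charge. That gives 5.55 for dusk and 2.34 for spring.

The two ways should meet at zero conversion, but here they part, and the raw ratio is the one that cheats. At dusk's first reading the left-handed substrate stood at 38.0% of its charge, less than the right-handed at 84.0%, so the favoured substrate had thinned its own supply. Both values of s remain readings with their scatter.

Red's temperature lies near the middle of dusk's and spring's, so I take the geometric mean and estimate the selectivity factor for red at 3.60. The same mean of the left-handed first-reading paces, 0.242 h⁻¹ and 0.686 h⁻¹, gives 0.407 h⁻¹. Held for 10 h, that leaves f(left) = 1.70% and f(right) = 32.3%. The excess, (f(right) − f(left)) / (sum of the two product fractions), is then 18.4% for red. Green is the coldest flask. The colder dusk run reads a higher s than spring and a lower pace, though the two runs also differ in racemization catalyst, so I expect green to lead.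

The forecast also names green, with 7% for blue, 60% for green and 27% for red, on the ground that “selectivity falls with heat”. For red it is higher than my figure.

The flasks give 2.61% for blue, 63.0% for green and 24.3% for red, so green leads.

reagent + free catalyst + right-handed substrate → free catalyst + right-handed product (k = 1.70 M⁻² min⁻¹, Ea = 71.0 kJ mol⁻¹); left-handed substrate + racemization catalyst ⇌ right-handed substrate + racemization catalyst, rate k2*[racemization catalyst]*[left-handed substrate] forward; the back reaction follows from the equilibrium constant (k = 0.0110 M⁻¹ min⁻¹, Ea = 77.0 kJ mol⁻¹); 2 free catalyst ⇌ resting dimer, settled at all times (K = 86.0 M⁻¹, ΔH = −71.0 kJ mol⁻¹); reagent + free catalyst + left-handed substrate → free catalyst + left-handed product (k = 3.91 M⁻² min⁻¹, Ea = 46.0 kJ mol⁻¹); (constants at 100 °C) Red kept 4.2% of its left-handed substrate at 10.0 h. With 3.60 the rule puts the right-handed at 41.4%, against 39% in the flask, and the excess at 24.1%. A neighbouring flask is red with 0.044 M of free catalyst, and it kept 1.9% of its left-handed substrate. There the rule puts the right-handed at 33.0%, against 30% in that flask, and the excess at 18.8%, where the flask gives 18.8%.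

Readings and results were generated by integration with constants of no real substance, noise included.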